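Ring A is made last, on a finished, enantiopure ring C. Ring A carries oxygens on C5, C7 and C8a, the prenyl group on C6 between two of them and hydrogen on C8; a vinylketene (C5, C8, C8a, C4a) plus an ynol ether (C6, C7) delivers exactly this pattern when C4a=C8a is the enol ether alkene of a dihydropyran. One photochemical–thermal operation (Wolff shift, [2+2], 4π opening, 6π closure) forms C8–C8a, C5–C6, C7–C8 and C4a–C5 and leaves a free C5 phenol beside the C7 methyl ether. The precursor is an (S)-2-(4-methoxyphenyl)dihydropyran bearing a diazoacetyl group on the enol ether carbon, its stereocentre set by transfer hydrogenation.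

Key step: step 8

Remark on the chemistry: the target SMILES corresponds to the (2S) flavan; flavan locants (O1, C2–C4, C4a, C5–C8, C8a) are used for ring atoms from the lactone stage onward.

Step 1
Reactants: 1 anisole; 2 glutaric anhydride
Product: 3 5-(4-methoxyphenyl)-5-oxopentanoic acid
Conditions: AlCl3 (2.2 equiv), CH2Cl2, 0 °C → rt; aq. HCl
Reagents that add atoms: none
Why: Friedel–Crafts acylation with the AlCl3-activated cyclic anhydride attacks anisole para to the methoxy group and stops at monoacylation because the aryl ketone formed is deactivated.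

Step 2
Reactants: 3 5-(4-methoxyphenyl)-5-oxopentanoic acid
Product: 5 (S)-6-(4-methoxyphenyl)tetrahydro-2H-pyran-2-one, via (S)-hydroxy acid 4 (not isolated)
Conditions: RuCl[(S,S)-TsDPEN](p-cymene) (1 mol%), HCO2H/Et3N (5:2), EtOAc, 35 °C; extraction, then EDC·HCl, DMAP (cat.), CH2Cl2, 0 °C → rt
Reagents that add atoms: none
Why: Noyori-type asymmetric transfer hydrogenation of the aryl alkyl ketone, in which the (S,S)-diamine ruthenium hydride delivers hydride to the Re face through its six-membered CH/π-organised transition state and so sets the (S)-benzylic alcohol that becomes C2, is followed by a neutral carbodiimide (Steglich-type) lactonisation that never exposes the ionisable 4-methoxybenzylic C–O bond to strong acid.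

Step 3
Reactants: 5 (S)-6-(4-methoxyphenyl)tetrahydro-2H-pyran-2-one
Product: 6 (S)-2-(4-methoxyphenyl)-3,4-dihydro-2H-pyran-6-yl diphenyl phosphate
Conditions: (PhO)2P(O)Cl (1.3 equiv), DMPU, THF, −78 °C; KN(SiMe3)2 (1.2 equiv) added last
Reagents that add atoms: diphenyl chlorophosphate, O=P(Cl)(Oc1ccccc1)Oc1ccccc1
Why: O-phosphorylation of the lactone enolate, trapped as it forms so that Claisen self-condensation cannot compete, is the standard route to cyclic ketene acetal phosphates and removes only an α-CH2 proton, leaving the C2 stereocentre untouched.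

Step 4
Reactants: 6 (S)-2-(4-methoxyphenyl)-3,4-dihydro-2H-pyran-6-yl diphenyl phosphate
Product: 7 (S)-N-methoxy-2-(4-methoxyphenyl)-N-methyl-3,4-dihydro-2H-pyran-6-carboxamide
Conditions: Pd(PPh3)4 (5 mol%), CO (1 atm), MeNH(OMe)·HCl, Et3N, DMF, 50 °C
Reagents that add atoms: carbon monoxide, [C-]#[O+]; N,O-dimethylhydroxylamine hydrochloride, CNOC.Cl
Why: Palladium-catalysed carbonylation (oxidative addition of zerovalent palladium into the vinyl C–O(P) bond, CO insertion, aminolysis of the acylpalladium) is established as alkoxy- and aminocarbonylation for lactone- and lactam-derived ketene acetal phosphates and triflates and attaches the carbonyl carbon to the enol ether carbon directly at the Weinreb amide level.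

Step 5
Reactants: 7 (S)-N-methoxy-2-(4-methoxyphenyl)-N-methyl-3,4-dihydro-2H-pyran-6-carboxamide
Product: 8 1-[(S)-2-(4-methoxyphenyl)-3,4-dihydro-2H-pyran-6-yl]ethanone
Conditions: MeMgBr (1.5 equiv), THF, −20 → 0 °C; aq. NH4Cl
Reagents that add atoms: methylmagnesium bromide, C[Mg]Br
Why: Weinreb ketone synthesis, in which the chelated tetrahedral magnesium adduct persists until the quench and so stops the Grignard addition at the methyl ketone.

Step 6
Reactants: 8 1-[(S)-2-(4-methoxyphenyl)-3,4-dihydro-2H-pyran-6-yl]ethanone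
Product: 10 2-diazo-1-[(S)-2-(4-methoxyphenyl)-3,4-dihydro-2H-pyran-6-yl]ethanone, via trifluoroacetyl diketone 9 (not isolated)
Conditions: LiN(SiMe3)2, THF, −78 °C; CF3CO2CH2CF3, −78 °C; pH 5 buffer work-up, then 4-acetamidobenzenesulfonyl azide, Et3N, H2O (1 equiv), MeCN, rt
Reagents that add atoms: 4-acetamidobenzenesulfonyl azide, CC(=O)Nc1ccc(cc1)S(=O)(=O)N=[N+]=[N-]; 2,2,2-trifluoroethyl trifluoroacetate, O=C(OCC(F)(F)F)C(F)(F)F (its CF3CO group is carried by 9 only)
Why: Detrifluoroacetylative diazo transfer (Claisen trifluoroacetylation of the kinetic methyl enolate, then Regitz-type transfer from the sulfonyl azide with loss of the trifluoroacetyl group) is the standard entry to conjugated diazomethyl ketones and avoids acylating diazomethane with an enoyl chloride, where dipolar cycloaddition to the alkene competes.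

Step 7
Reactants: 11 chloroacetaldehyde dimethyl acetal; 12 prenyl bromide (1-bromo-3-methylbut-2-ene)
Product: 14 1-methoxy-5-methylhex-4-en-1-yne, via lithium methoxyacetylide 13 (not isolated)
Conditions: LiNEt2 (3 equiv), THF, 0 °C; then 12, DMPU, −78 °C → rt
Reagents that add atoms: none
Why: Base-induced loss of methanol and of HCl from the chloroacetal and deprotonation give lithium methoxyacetylide, whose SN2 alkylation at the primary carbon of prenyl bromide in a dipolar aprotic cosolvent is an ordinary acetylide alkylation, and the methyl ynol ether formed has no β-hydrogen for retro-ene loss of an alkene on later heating.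

Step 8
Reactants: 10 2-diazo-1-[(S)-2-(4-methoxyphenyl)-3,4-dihydro-2H-pyran-6-yl]ethanone; 14 1-methoxy-5-methylhex-4-en-1-yne
Product: 19 (S)-5-hydroxy-7,4'-dimethoxy-6-prenylflavan, via vinylketene 15 (not isolated), via vinylcyclobutenone 16 (not isolated), via dienylketene 17 (not isolated), via cyclohexadienone 18 (not isolated)
Conditions: 14 (1.5 equiv), hν (300–365 nm, Pyrex), degassed toluene, rt, until N2 evolution ends; then 90 °C
Reagents that add atoms: none
Why: Light expels N2 from 10 and the ring carbon C8a shifts from the carbonyl carbon to the former diazo carbon C8 (photo-Wolff rearrangement), so that vinylketene 15 carries the future C5 as its ketene carbon. The prenyl-bearing carbon of 14, the nucleophilic carbon β to oxygen, attacks that ketene carbon in a regiospecific [2+2] (bonds C5–C6 and C7–C8) to give cyclobutenone 16, which on warming opens reversibly by a 4π electrocyclic reaction to dienylketene 17. Ring A then closes by a thermal, disrotatory 6π electrocyclisation of 17 that forms C4a–C5, and dienone 18 tautomerises to the phenol. The closest known reaction type is the Danheiser benzannulation in its diazoketone version with alkoxy- and siloxyalkynes, which also tolerates electron-rich heteroaryl diazoketones. No stereocentre is created in the product (the centres of 16 and 18 are transient), and C2, set in step 2, is not touched by the neutral, acid-free medium. The one selectivity required is the orientation of the [2+2], which the polarisation of the ynol ether fixes, so prenyl can only end on C6 between O5 and O7, while the filtered light excites the diazoketone and not the anisyl ring or the prenyl alkene.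

Step 9
Reactants: 19 (S)-5-hydroxy-7,4'-dimethoxy-6-prenylflavan
Product: 20 (S)-5,7,4'-trimethoxy-6-prenylflavan (target)
Conditions: MeI (3 equiv), K2CO3 (3 equiv), DMF, rt
Reagents that add atoms: iodomethane, CI
Why: Williamson etherification of the C5 phenoxide, the only acidic site, under mild carbonate base that leaves the C2 benzylic ether and the prenyl alkene untouched.

Compound list
1 | anisole | COc1ccccc1 | starting material
2 | glutaric anhydride | O=C1CCCC(=O)O1 | starting material
3 | 5-(4-methoxyphenyl)-5-oxopentanoic acid | COc1ccc(C(=O)CCCC(=O)O)cc1 | intermediate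
4 | (S)-5-hydroxy-5-(4-methoxyphenyl)pentanoic acid | COc1ccc([C@@H](O)CCCC(=O)O)cc1 | intermediate
5 | (S)-6-(4-methoxyphenyl)tetrahydro-2H-pyran-2-one | COc1ccc([C@@H]2CCCC(=O)O2)cc1 | intermediate
6 | (S)-2-(4-methoxyphenyl)-3,4-dihydro-2H-pyran-6-yl diphenyl phosphate | COc1ccc([C@@H]2CCC=C(OP(=O)(Oc3ccccc3)Oc3ccccc3)O2)cc1 | intermediate
7 | (S)-N-methoxy-2-(4-methoxyphenyl)-N-methyl-3,4-dihydro-2H-pyran-6-carboxamide | COc1ccc([C@@H]2CCC=C(C(=O)N(C)OC)O2)cc1 | intermediate
8 | 1-[(S)-2-(4-methoxyphenyl)-3,4-dihydro-2H-pyran-6-yl]ethanone | COc1ccc([C@@H]2CCC=C(C(C)=O)O2)cc1 | intermediate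
9 | 4,4,4-trifluoro-1-[(S)-2-(4-methoxyphenyl)-3,4-dihydro-2H-pyran-6-yl]butane-1,3-dione | COc1ccc([C@@H]2CCC=C(C(=O)CC(=O)C(F)(F)F)O2)cc1 | intermediate
10 | 2-diazo-1-[(S)-2-(4-methoxyphenyl)-3,4-dihydro-2H-pyran-6-yl]ethanone | COc1ccc([C@@H]2CCC=C(C(=O)C=[N+]=[N-])O2)cc1 | intermediate
11 | chloroacetaldehyde dimethyl acetal (2-chloro-1,1-dimethoxyethane) | COC(CCl)OC | starting material
12 | prenyl bromide (1-bromo-3-methylbut-2-ene) | CC(C)=CCBr | starting material
13 | lithium methoxyacetylide | [Li]C#COC | intermediate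
14 | 1-methoxy-5-methylhex-4-en-1-yne | COC#CCC=C(C)C | intermediate
15 | 2-[(S)-2-(4-methoxyphenyl)-3,4-dihydro-2H-pyran-6-yl]ethen-1-one (vinylketene) | COc1ccc([C@@H]2CCC=C(C=C=O)O2)cc1 | intermediate
16 | 3-methoxy-4-[(S)-2-(4-methoxyphenyl)-3,4-dihydro-2H-pyran-6-yl]-2-(3-methylbut-2-en-1-yl)cyclobut-2-en-1-one (either configuration at the cyclobutenone sp3 carbon) | COc1ccc([C@@H]2CCC=C(C3C(OC)=C(CC=C(C)C)C3=O)O2)cc1 | intermediate
17 | (3E)-3-methoxy-4-[(S)-2-(4-methoxyphenyl)-3,4-dihydro-2H-pyran-6-yl]-2-(3-methylbut-2-en-1-yl)buta-1,3-dien-1-one (pyranyl group cis to the ketene-bearing carbon) | COc1ccc([C@@H]2CCC=C(/C=C(OC)\C(CC=C(C)C)=C=O)O2)cc1 | intermediate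
18 | (2S)-7-methoxy-2-(4-methoxyphenyl)-6-(3-methylbut-2-en-1-yl)-3,4-dihydro-2H-chromen-5(4aH)-one (either configuration at C4a) | COc1ccc([C@@H]2CCC3C(=O)C(CC=C(C)C)=C(OC)C=C3O2)cc1 | intermediate
19 | (S)-5-hydroxy-7,4'-dimethoxy-6-prenylflavan [(2S)-7-methoxy-2-(4-methoxyphenyl)-6-(3-methylbut-2-en-1-yl)chroman-5-ol] | COc1ccc([C@@H]2CCc3c(cc(OC)c(CC=C(C)C)c3O)O2)cc1 | intermediate
20 | (S)-5,7,4'-trimethoxy-6-prenylflavan [(2S)-5,7-dimethoxy-2-(4-methoxyphenyl)-6-(3-methylbut-2-en-1-yl)chromane] | COc1ccc([C@@H]2CCc3c(cc(OC)c(CC=C(C)C)c3OC)O2)cc1 | target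

Total step count: 9 steps.
Longest linear sequence: 8 steps (steps 1–6, 8 and 9); the ynol ether branch is step 7.

Steps most likely to fail

Step 8. What may go wrong: after loss of N2 the oxygen-substituted vinyl group may migrate too slowly, so that carbene side reactions, ketene dimerisation or light-induced decay of the ynol ether outrun the [2+2] capture. The fallback is a classical, non-photochemical assembly of the flavan that sets out from prenyl bromide 12 and comes back to the route at target 20.
- 3,5-Dimethoxyphenol is silylated (i-Pr3SiCl, imidazole, DMF) to (3,5-dimethoxyphenoxy)triisopropylsilane F1.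
- Directed lithiation between the two methoxy groups (n-BuLi, THF, 0 °C) and allylation with 12 (CuBr·SMe2 cat.) should give [3,5-dimethoxy-4-(3-methylbut-2-en-1-yl)phenoxy]triisopropylsilane F2.
- Bu4NF in THF frees 3,5-dimethoxy-4-(3-methylbut-2-en-1-yl)phenol F3, whose two ortho positions are equivalent.
- Magnesium-mediated ortho-formylation (MgCl2, Et3N, paraformaldehyde, MeCN, reflux) therefore gives a single aldehyde, 6-hydroxy-2,4-dimethoxy-3-(3-methylbut-2-en-1-yl)benzaldehyde F4.
- Claisen–Schmidt condensation with 4-methoxyacetophenone (KOH, EtOH) gives (E)-3-[6-hydroxy-2,4-dimethoxy-3-(3-methylbut-2-en-1-yl)phenyl]-1-(4-methoxyphenyl)prop-2-en-1-one F5.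
- Transfer hydrogenation of both the enone C=C and the C=O with RuCl[(R,R)-TsDPEN](p-cymene), HCO2H/Et3N, should give (R)-2-[3-hydroxy-3-(4-methoxyphenyl)propyl]-3,5-dimethoxy-4-(3-methylbut-2-en-1-yl)phenol F6, with the isolated prenyl alkene untouched.
- Mitsunobu cyclisation (PPh3, diisopropyl azodicarboxylate, THF, 0 °C) closes O1–C2 with inversion and gives 20.

Step 7. What may go wrong: N-alkylation of the liberated diethylamine by prenyl bromide may compete with C-alkylation of the acetylide, and residual base may isomerise the skipped enyne to an allenyl ether. The fallback replaces the methyl ynol ether by a silyl ynol ether made through ynolate O-silylation; it sets out from 12 and comes back at target 20.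
- 12 and LiC≡CH·H2NCH2CH2NH2 in DMSO give 5-methylhex-4-en-1-yne F7.
- Lithiation (n-BuLi, THF, −78 °C), oxidation of the acetylide to the lithium ynolate with t-BuOOLi (from t-BuOOH and LiN(SiMe3)2) and silylation with i-Pr3SiOSO2CF3 give triisopropyl[(5-methylhex-4-en-1-yn-1-yl)oxy]silane F8.
- F8 and diazoketone 10 under the conditions of step 8 should give (S)-5-hydroxy-4'-methoxy-6-prenyl-7-(triisopropylsilyloxy)flavan F9.
- Bu4NF in THF gives (S)-5,7-dihydroxy-4'-methoxy-6-prenylflavan F10.
- MeI (excess), K2CO3, DMF methylates both phenols and gives 20.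

Step 4. What may go wrong: CO-saturated palladium may add too slowly into the C–O(P) bond and the weakly nucleophilic hydroxylamine may capture the acylpalladium sluggishly, so that hydrolysis of the ketene acetal phosphate back to the lactone wins. The fallback sets out from 6 and comes back at methyl ketone 8.
- Stille coupling of 6 with tributyl(1-ethoxyvinyl)stannane (Pd(PPh3)4, LiCl, THF, reflux) is a CO-free coupling known for lactone-derived ketene acetal phosphates. It gives (S)-6-(1-ethoxyvinyl)-2-(4-methoxyphenyl)-3,4-dihydro-2H-pyran F11.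
- Brief mild hydrolysis (oxalic acid, wet THF, 0 °C) should protonate the terminal CH2 of the acyclic enol ether preferentially and give 8 directly, which also removes step 5.

Further compounds
F1 | step 8 | (3,5-dimethoxyphenoxy)triisopropylsilane | COc1cc(OC)cc(O[Si](C(C)C)(C(C)C)C(C)C)c1
F2 | step 8 | [3,5-dimethoxy-4-(3-methylbut-2-en-1-yl)phenoxy]triisopropylsilane | COc1cc(O[Si](C(C)C)(C(C)C)C(C)C)cc(OC)c1CC=C(C)C
F3 | step 8 | 3,5-dimethoxy-4-(3-methylbut-2-en-1-yl)phenol | COc1cc(O)cc(OC)c1CC=C(C)C
F4 | step 8 | 6-hydroxy-2,4-dimethoxy-3-(3-methylbut-2-en-1-yl)benzaldehyde | COc1cc(O)c(C=O)c(OC)c1CC=C(C)C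
F5 | step 8 | (E)-3-[6-hydroxy-2,4-dimethoxy-3-(3-methylbut-2-en-1-yl)phenyl]-1-(4-methoxyphenyl)prop-2-en-1-one | COc1ccc(C(=O)/C=C/c2c(O)cc(OC)c(CC=C(C)C)c2OC)cc1
F6 | step 8 | (R)-2-[3-hydroxy-3-(4-methoxyphenyl)propyl]-3,5-dimethoxy-4-(3-methylbut-2-en-1-yl)phenol | COc1ccc([C@H](O)CCc2c(O)cc(OC)c(CC=C(C)C)c2OC)cc1
F7 | step 7 | 5-methylhex-4-en-1-yne | C#CCC=C(C)C
F8 | step 7 | triisopropyl[(5-methylhex-4-en-1-yn-1-yl)oxy]silane | CC(C)=CCC#CO[Si](C(C)C)(C(C)C)C(C)C
F9 | step 7 | (S)-5-hydroxy-4'-methoxy-6-prenyl-7-(triisopropylsilyloxy)flavan | COc1ccc([C@@H]2CCc3c(cc(O[Si](C(C)C)(C(C)C)C(C)C)c(CC=C(C)C)c3O)O2)cc1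
F10 | step 7 | (S)-5,7-dihydroxy-4'-methoxy-6-prenylflavan | COc1ccc([C@@H]2CCc3c(cc(O)c(CC=C(C)C)c3O)O2)cc1
F11 | step 4 | (S)-6-(1-ethoxyvinyl)-2-(4-methoxyphenyl)-3,4-dihydro-2H-pyran | COc1ccc([C@@H]2CCC=C(C(=C)OCC)O2)cc1
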